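Read Saturday's flask at 3.00 h and again at 10.0 h, and watch both columns.

| flask | substrate | reagent | temperature | remark | time |
|---|---|---|---|---|---|
| Monday's | 0.050 M | 0.060 M | 20 °C | run made earlier |  |
| Saturday's | 0.034 M | 0.060 M | 35 °C | run made earlier |  |
| Wednesday's | 0.075 M | 0.060 M | 20 °C | run made earlier |  |
| south-east | 0.050 M (fed, over 4.0 h) | 0.0600 M | 35 °C | all else is in the flask from the start; the feed brings no volume worth counting | 10 h |
| north | 0.050 M | 0.0600 M (fed, over 4.0 h) |  | the addition at 15 °C, then warmed to 35 °C; the feed brings no volume worth counting | 10 h |
| east | 0.050 M | 0.0600 M (fed, over 4.0 h) | 35 °C | all else is in the flask from the start; the feed brings no volume worth counting | 10 h |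
| south | 0.050 M (in portions, 2, over 4.0 h) | 0.0600 M | 35 °C | first portion at the start, last at 4.0 h | 10 h |

- Monday's (time / h: side product A / %, target / %): 0.833: 7.2, 4.9; 3.00: 16.7, 11.1; 4.00: 19.0, 12.6; 6.00: 21.1, 13.1; 10.0: 23.1, 14.2; 12.0: 23.3, 13.7
- Saturday's (time / h: side product A / %, target / %): 1.50: 30.8, 20.5; 3.00: 32.1, 20.2; 5.00: 32.5, 17.5; 6.00: 32.5, 16.3; 8.00: 32.1, 14.2; 10.0: 32.1, 11.3
- Wednesday's (time / h: side product A / %, target / %): 2.00: 12.6, 9.1; 3.00: 15.8, 10.7; 4.00: 17.4, 11.6; 8.00: 20.3, 14.0; 12.0: 21.3, 14.0; 20.0: 22.5, 13.4

(scatter of a reading: 0.3 percentage points)

- a reading or a percentage of target counts all its forms, free or not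

1. which flask leads in amount of side product A, in percent of the substrate charged ("all alike" within 1.5 percentage points) (south-east / north / east / south / all alike)
2. how much side product A is there at the end, in percent of the substrate charged: south-east
3. how much side product A is there at the end, in percent of the substrate charged: north
4. how much side product A is there at the end, in percent of the substrate charged: east
5. how much side product A is there at the end, in percent of the substrate charged: south

1. The two columns seem to disagree. In Saturday's flask side product A stands at 32.1% at both times, as if the reaction had died, yet target falls from 20.2% to 11.3%, so something is still reacting. Together they count for 52.3% of the charge at 3.00 h.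

2. My reading is that target is lost by a step of its own, one that side product A does not share, and that rival steps took the uncounted share of the substrate. The plateau of side product A is then a branching share, the fraction of substrate that ends as A with the rivals at work (its selectivity), 32.1%, a reading in Saturday's flask at 35 °C with 0.034 M substrate.

3. At the other end I suppose a flask in which no rival takes substrate. A's part of the first A and target readings in Saturday's flask then gives 60.0%, a reading that I use as my upper estimate.

4. The approach to the plateau reads as a substrate lifetime of 0.468 h, a rough reading, shorter than the feed of 4.0 h. I take the rival to be pseudo-first-order in reagent, which Saturday's flask holds in excess.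

5. So east, fed with reagent, has received about 11.7% of its reagent within one lifetime, and I place it between 32.1% and 60.0%. South-east and south have their reagent in the flask from the start, so I place them at or a little above 32.1%. North runs its feed at 15 °C, and Monday's flask at 20 °C shows a lifetime by the same reckoning of 2.25 h and a last A reading of 23.3%, so I place north between that reading and 32.1%.

The forecast gave 6.5%, 28.5%, 31% and 17% for south-east, north, east and south, with east leading, on the ground that "Late substrate therefore meets dead reagent".

The flasks give 35.8%, 27.2%, 41.6% and 34.1% in that order, and east leads.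

    crystals ⇌ target, rate k1*(cs1 - [target]) while solid is left; crystals form when [target] > cs1 (solubility = 2.10 mM, k = 0.00720 s⁻¹)
    reagent + target → over-reaction product (k = 0.00120 M⁻¹ s⁻¹, Ea = 62.0 kJ mol⁻¹)
    substrate + reagent → side product B (k = 0.00370 M⁻¹ s⁻¹, Ea = 66.0 kJ mol⁻¹)
    substrate → side product A (k = 2.00 × 10⁻⁴ s⁻¹, Ea = 94.0 kJ mol⁻¹)
    substrate → target (k = 1.50 × 10⁻⁴ s⁻¹, Ea = 97.0 kJ mol⁻¹)
    2 substrate → homo dimer (k = 0.00210 M⁻¹ s⁻¹, Ea = 60.0 kJ mol⁻¹)
    (constants at 35 °C)

In east at 0.417 h, substrate's half-life by the step to side product A is 0.96 h, while by the step with reagent it is 9.0 h, ten times longer. East ends with 6.32% side product B against 33.3% in south-east, and with 41.6% A, above 32.1% and below 60.0%.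

For the flask like east but charged with 0.020 M substrate, the same reckoning places side product A between 32.1% and 60.0%, both read in Saturday's flask. That flask gives 47.0%, inside it, with 7.90% side product B.

The runs come from a simulation with constants of no real substance; noise was put on by code.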